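## Retrosynthetic overview

1. The target is the 4-O-acetate, 3-O-(2R)-2-methylbutanoate of a trans-3β,4α-diol, which comes from hydroxyl-directed reduction of a 4α-hydroxy-3-ketone.
2. Key disconnection C3–C4: the α-ketol opens to a keto aldehyde. Forward, a carbene-bound acyl anion at C3 adds to the methyl ketone carbon C4 and closes ring A last.
3. C1–C10: the C1–C3 unit enters as a masked propanal homoenolate (but-3-enyl copper reagent) by conjugate addition to (+)-verbenone, so this three-carbon unit reacts with reversed polarity at both ends.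
4. Ring B is not built: it is the six-membered ring of verbenone, released by cyclobutane cleavage. The same cleavage turns the gem-dimethyl bridge into the isopropenyl (later acetyl) group trans to the new chain. The isopropylidene group comes from acetone.
5. Ring order: ring B (chiral pool) first, ring A last.

Assumption: eudesmane numbering (C1–C15) is used for the target carbons; (1R,5R)-(+)-verbenone and (2R)-2-methylbutanoic acid are bought as single enantiomers (the former is otherwise an allylic oxidation away from (+)-α-pinene).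

## Route

Step 1
Reactants: 1 (1R,5R)-(+)-verbenone; 2 but-3-en-1-ylmagnesium bromide
Product: 4 (1R,4R,5R)-4-(but-3-en-1-yl)-4,6,6-trimethylbicyclo[3.1.1]heptan-2-one, via bromomagnesium enolate 3 (not isolated)
Conditions: 2 (1.5 equiv), CuBr·SMe2 (10 mol %), THF, −40 to 0 °C; then NH4Cl aq
Reagents that add atoms: but-3-en-1-ylmagnesium bromide, C=CCC[Mg]Br
Why: Copper-catalysed 1,4-addition of a Grignard reagent whose butenyl group is a masked propanal homoenolate; the reagent attacks the enone face away from the gem-dimethyl bridge, which fixes the new quaternary centre (later C10) with the chain anti to the bridge.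

Step 2
Reactants: 4 (1R,4R,5R)-4-(but-3-en-1-yl)-4,6,6-trimethylbicyclo[3.1.1]heptan-2-one
Product: 7 (3R,4S)-3-(but-3-en-1-yl)-3-methyl-4-(prop-1-en-2-yl)cyclohexan-1-one, via iodo silyl enol ether 5 (not isolated), via isopropenyl silyl enol ether 6 (not isolated)
Conditions: Me3SiCl, NaI, MeCN, 0 °C; then DBU, 60 °C; then 1 M HCl aq, 0 °C
Reagents that add atoms: none
Why: Silyl activation of the ketone and iodide attack cleave the strained cyclobutane bond between the α-bridgehead and the gem-dimethyl carbon (homoconjugate opening of a cycloalkyl ketone by Me3SiI), E2 of the tertiary iodide toward a methyl group gives the isopropenyl group, and acid frees the ketone; no stereocentre is touched, so chain and isopropenyl end up trans on ring B.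

Step 3
Reactants: 7 (3R,4S)-3-(but-3-en-1-yl)-3-methyl-4-(prop-1-en-2-yl)cyclohexan-1-one; 8 acetone; 9 acetic anhydride
Product: 13 (4S,5R)-5-(but-3-en-1-yl)-5-methyl-4-(prop-1-en-2-yl)-2-(propan-2-ylidene)cyclohexan-1-one, via lithium enolate 10 (not isolated), via lithium aldolate 11 (not isolated), via tertiary acetate 12 (not isolated)
Conditions: LiN(iPr)2, THF, −78 °C; 8; then 9, −78 to 0 °C; then DBU, rt
Reagents that add atoms: acetone, CC(C)=O
Why: Kinetic deprotonation at the α-CH2 remote from the quaternary carbon (C7), aldol addition to acetone, acetylation of the aldolate and E1cB elimination give the conjugated tetrasubstituted enone (aldol condensation); no stereocentre is set.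

Step 4
Reactants: 13 (4S,5R)-5-(but-3-en-1-yl)-5-methyl-4-(prop-1-en-2-yl)-2-(propan-2-ylidene)cyclohexan-1-one
Product: 15 3-[(1R,2R)-2-acetyl-1-methyl-5-oxo-4-(propan-2-ylidene)cyclohexyl]propanal, via tetraol 14 (not isolated)
Conditions: OsO4 (2 mol %), NaIO4 (5 equiv), 2,6-lutidine, dioxane/H2O 3:1, rt
Reagents that add atoms: OsO4, O=[Os](=O)(=O)=O; NaIO4, [Na+].[O-]I(=O)(=O)=O
Why: Lemieux–Johnson oxidation: OsO4 dihydroxylates only the electron-rich mono- and 1,1-disubstituted alkenes and periodate cleaves the diols, while the hindered, electron-poor tetrasubstituted enone alkene is left; the stereocentres are untouched.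

Step 5
Reactants: 15 3-[(1R,2R)-2-acetyl-1-methyl-5-oxo-4-(propan-2-ylidene)cyclohexyl]propanal
Product: 16 (1S,4aR,8aR)-1-hydroxy-1,4a-dimethyl-7-(propan-2-ylidene)-3,4,4a,5,8,8a-hexahydronaphthalene-2,6(1H,7H)-dione
Conditions: 6,7-dihydro-2-(pentafluorophenyl)-5H-pyrrolo[2,1-c][1,2,4]triazol-2-ium tetrafluoroborate (15 mol %), Et3N (15 mol %), toluene, rt
Reagents that add atoms: none
Why: Intramolecular crossed aldehyde–ketone benzoin reaction: the carbene turns the aldehyde carbon C3 into an acyl anion equivalent (Breslow intermediate) that adds to the methyl ketone carbon C4, closing ring A on trans-diequatorial substituents (trans-decalin); in the chair transition state the enaminol O–H must hydrogen-bond to the ketone oxygen while the bulky azolium stays pseudo-equatorial, which is predicted to place the new OH equatorial (4α) and the methyl axial (4β), and the conjugated, hindered C8 ketone (bridged ring) should not compete.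

Step 6
Reactants: 16 (1S,4aR,8aR)-1-hydroxy-1,4a-dimethyl-7-(propan-2-ylidene)-3,4,4a,5,8,8a-hexahydronaphthalene-2,6(1H,7H)-dione
Product: 17 (4aR,5S,6S,8aR)-5,6-dihydroxy-5,8a-dimethyl-3-(propan-2-ylidene)-3,4,4a,5,6,7,8,8a-octahydronaphthalen-2(1H)-one
Conditions: Me4NBH(OAc)3, MeCN/AcOH 1:1, −20 °C
Reagents that add atoms: none
Why: Hydroxyl-directed (Saksena–Evans) reduction: the 4α-OH binds boron and delivers hydride to the α face of C3, giving the equatorial 3β-alcohol trans to the tertiary OH; the enone ketone has no neighbouring hydroxyl and is not reduced by this reagent.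

Step 7
Reactants: 17 (4aR,5S,6S,8aR)-5,6-dihydroxy-5,8a-dimethyl-3-(propan-2-ylidene)-3,4,4a,5,6,7,8,8a-octahydronaphthalen-2(1H)-one; 18 (2R)-2-methylbutanoic acid
Product: 19 (1S,2S,4aR,8aR)-1-hydroxy-1,4a-dimethyl-6-oxo-7-(propan-2-ylidene)decahydronaphthalen-2-yl (2R)-2-methylbutanoate
Conditions: 18 (1.3 equiv), DCC, DMAP (10 mol %), CH2Cl2, 0 °C to rt
Reagents that add atoms: (2R)-2-methylbutanoic acid, CC[C@@H](C)C(O)=O
Why: Steglich esterification: only the secondary equatorial 3β-OH is acylated, the tertiary OH is inert under these conditions, and the α-stereocentre of the acid is retained at low temperature.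

Step 8
Reactants: 19 (1S,2S,4aR,8aR)-1-hydroxy-1,4a-dimethyl-6-oxo-7-(propan-2-ylidene)decahydronaphthalen-2-yl (2R)-2-methylbutanoate; 9 acetic anhydride
Product: 20 (1S,2S,4aR,8aR)-1-(acetyloxy)-1,4a-dimethyl-6-oxo-7-(propan-2-ylidene)decahydronaphthalen-2-yl (2R)-2-methylbutanoate
Conditions: 9, Sc(OTf)3 (5 mol %), MeCN, −20 °C
Reagents that add atoms: acetic anhydride, CC(=O)OC(C)=O
Why: Sc(OTf)3-catalysed acylation of a hindered tertiary alcohol under non-basic conditions (no alkoxide, hence no 1,2-migration of the neighbouring ester); no stereocentre is touched.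

## Compound list

1 | (1R,5R)-(+)-verbenone, (1R,5R)-4,6,6-trimethylbicyclo[3.1.1]hept-3-en-2-one | CC1=CC(=O)[C@@H]2C[C@H]1C2(C)C | starting material
2 | but-3-en-1-ylmagnesium bromide | C=CCC[Mg]Br | starting material
3 | bromomagnesium enolate of 4 (O–MgBr on C2, C2=C3 double bond, other centres as in 4), not isolated | C[C@@]1(CCC=C)C=C(O[Mg]Br)[C@@H]2C[C@H]1C2(C)C | intermediate
4 | (1R,4R,5R)-4-(but-3-en-1-yl)-4,6,6-trimethylbicyclo[3.1.1]heptan-2-one | C[C@@]1(CCC=C)CC(=O)[C@@H]2C[C@H]1C2(C)C | intermediate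
5 | {[(4R,5R)-5-(but-3-en-1-yl)-4-(2-iodopropan-2-yl)-5-methylcyclohex-1-en-1-yl]oxy}trimethylsilane, not isolated | C[C@@]1(CCC=C)CC(O[Si](C)(C)C)=CC[C@H]1C(C)(C)I | intermediate
6 | {[(4S,5R)-5-(but-3-en-1-yl)-5-methyl-4-(prop-1-en-2-yl)cyclohex-1-en-1-yl]oxy}trimethylsilane, not isolated | C[C@@]1(CCC=C)CC(O[Si](C)(C)C)=CC[C@H]1C(C)=C | intermediate
7 | (3R,4S)-3-(but-3-en-1-yl)-3-methyl-4-(prop-1-en-2-yl)cyclohexan-1-one | C[C@@]1(CCC=C)CC(=O)CC[C@H]1C(C)=C | intermediate
8 | acetone | CC(C)=O | starting material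
9 | acetic anhydride | CC(=O)OC(C)=O | starting material
10 | lithium (4S,5R)-5-(but-3-en-1-yl)-5-methyl-4-(prop-1-en-2-yl)cyclohex-1-en-1-olate, not isolated | C[C@@]1(CCC=C)CC(O[Li])=CC[C@H]1C(C)=C | intermediate
11 | lithium 2-[(4R,5S)-4-(but-3-en-1-yl)-4-methyl-2-oxo-5-(prop-1-en-2-yl)cyclohexyl]propan-2-olate (both epimers at ring C1), not isolated | C[C@@]1(CCC=C)CC(=O)C(C(C)(C)O[Li])C[C@H]1C(C)=C | intermediate
12 | 2-[(4R,5S)-4-(but-3-en-1-yl)-4-methyl-2-oxo-5-(prop-1-en-2-yl)cyclohexyl]propan-2-yl acetate (both epimers at ring C1), not isolated | C[C@@]1(CCC=C)CC(=O)C(C(C)(C)OC(C)=O)C[C@H]1C(C)=C | intermediate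
13 | (4S,5R)-5-(but-3-en-1-yl)-5-methyl-4-(prop-1-en-2-yl)-2-(propan-2-ylidene)cyclohexan-1-one | C[C@@]1(CCC=C)CC(=O)C(=C(C)C)C[C@H]1C(C)=C | intermediate
14 | (4R,5R)-5-(3,4-dihydroxybutyl)-4-(1,2-dihydroxypropan-2-yl)-5-methyl-2-(propan-2-ylidene)cyclohexan-1-one (epimers at the two new carbinol carbons), not isolated | C[C@@]1(CCC(O)CO)CC(=O)C(=C(C)C)C[C@H]1C(C)(O)CO | intermediate
15 | 3-[(1R,2R)-2-acetyl-1-methyl-5-oxo-4-(propan-2-ylidene)cyclohexyl]propanal | C[C@@]1(CCC=O)CC(=O)C(=C(C)C)C[C@H]1C(C)=O | intermediate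
16 | (1S,4aR,8aR)-1-hydroxy-1,4a-dimethyl-7-(propan-2-ylidene)-3,4,4a,5,8,8a-hexahydronaphthalene-2,6(1H,7H)-dione (4α-hydroxyeudesm-7(11)-ene-3,8-dione) | O=C1CC[C@]2(C)CC(=O)C(=C(C)C)C[C@H]2[C@]1(C)O | intermediate
17 | (4aR,5S,6S,8aR)-5,6-dihydroxy-5,8a-dimethyl-3-(propan-2-ylidene)-3,4,4a,5,6,7,8,8a-octahydronaphthalen-2(1H)-one (3β,4α-dihydroxyeudesm-7(11)-en-8-one) | O[C@H]1CC[C@]2(C)CC(=O)C(=C(C)C)C[C@H]2[C@]1(C)O | intermediate
18 | (2R)-2-methylbutanoic acid | CC[C@@H](C)C(O)=O | starting material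
19 | (1S,2S,4aR,8aR)-1-hydroxy-1,4a-dimethyl-6-oxo-7-(propan-2-ylidene)decahydronaphthalen-2-yl (2R)-2-methylbutanoate | CC[C@@H](C)C(=O)O[C@H]1CC[C@]2(C)CC(=O)C(=C(C)C)C[C@H]2[C@]1(C)O | intermediate
20 | (1S,2S,4aR,8aR)-1-(acetyloxy)-1,4a-dimethyl-6-oxo-7-(propan-2-ylidene)decahydronaphthalen-2-yl (2R)-2-methylbutanoate (3β-acyloxy, 4α-acetoxy, 4β-methyl, 5α-H, 10β-methyl) | CC[C@@H](C)C(=O)O[C@H]1CC[C@]2(C)CC(=O)C(=C(C)C)C[C@H]2[C@]1(C)OC(C)=O | target

## Step count and risks

Total steps: 8. Longest linear sequence: 8 steps (1 to 20).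

**Step 5 (carbene benzoin closure).** The methyl ketone is hindered, and the wanted C4 epimer (methyl axial, syn to the C10 methyl) is the less stable one. The other transition state, or retro-benzoin equilibration, could therefore give the 4-epimer. Fallback, from 13 back to 16: ring-closing metathesis of the butenyl and isopropenyl groups of 13 (second-generation Grubbs catalyst, CH2Cl2, 40 °C) gives the diene (4aR,8aR)-5,8a-dimethyl-3-(propan-2-ylidene)-3,4,4a,7,8,8a-hexahydronaphthalen-2(1H)-one F1. OsO4 (cat.)/N-methylmorpholine N-oxide dihydroxylates its trisubstituted alkene from the α face, opposite the angular methyl, to the cis-diol (4aR,5S,6R,8aR)-5,6-dihydroxy-5,8a-dimethyl-3-(propan-2-ylidene)-3,4,4a,5,6,7,8,8a-octahydronaphthalen-2(1H)-one F2, in which C4 is already correct. Oxidation of the secondary alcohol (SO3·pyridine, DMSO, Et3N) gives 16, and step 6 sets C3 as before.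

**Step 2 (cyclobutane opening).** Me3SiI or adventitious HI may add to the terminal alkene, and the elimination could give some isopropylidene isomer. Fallback, from 4 back to 7: acetolytic opening (BF3·OEt2, Zn(OAc)2, Ac2O, rt) traps the cation as acetate and the enol as enol acetate, giving (4R,5R)-4-[2-(acetyloxy)propan-2-yl]-5-(but-3-en-1-yl)-5-methylcyclohex-1-en-1-yl acetate F3. K2CO3 in MeOH at 50 °C removes both acetyl groups to give the hydroxy ketone (3R,4R)-3-(but-3-en-1-yl)-4-(2-hydroxypropan-2-yl)-3-methylcyclohexan-1-one F4. Syn-dehydration toward a methyl group with methyl N-(triethylammoniosulfonyl)carbamate (Burgess reagent) in toluene at 60 °C gives 7.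

**Step 3 (one-pot isopropylidene installation).** Proton transfer to acetone or retro-aldol before acetylation can return 7, and O-acetylation of the enolate is a side path. Fallback, from 6 back to 13: step 2 is worked up without acid so that the regiodefined silyl enol ether 6 is kept. Mukaiyama aldol addition of 6 to acetone (TiCl4, CH2Cl2, −78 °C) gives the β-hydroxy ketone (4S,5R)-5-(but-3-en-1-yl)-2-(2-hydroxypropan-2-yl)-5-methyl-4-(prop-1-en-2-yl)cyclohexan-1-one F5 (epimers at C2). This is dehydrated (MsCl, Et3N, then DBU) to 13.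

Further compounds
F1 | step 5 | (4aR,8aR)-5,8a-dimethyl-3-(propan-2-ylidene)-3,4,4a,7,8,8a-hexahydronaphthalen-2(1H)-one | CC1=CCC[C@]2(C)CC(=O)C(=C(C)C)C[C@H]21
F2 | step 5 | (4aR,5S,6R,8aR)-5,6-dihydroxy-5,8a-dimethyl-3-(propan-2-ylidene)-3,4,4a,5,6,7,8,8a-octahydronaphthalen-2(1H)-one | O[C@@H]1CC[C@]2(C)CC(=O)C(=C(C)C)C[C@H]2[C@]1(C)O
F3 | step 2 | (4R,5R)-4-[2-(acetyloxy)propan-2-yl]-5-(but-3-en-1-yl)-5-methylcyclohex-1-en-1-yl acetate | C[C@@]1(CCC=C)CC(OC(C)=O)=CC[C@H]1C(C)(C)OC(C)=O
F4 | step 2 | (3R,4R)-3-(but-3-en-1-yl)-4-(2-hydroxypropan-2-yl)-3-methylcyclohexan-1-one | C[C@@]1(CCC=C)CC(=O)CC[C@H]1C(C)(C)O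
F5 | step 3 | (4S,5R)-5-(but-3-en-1-yl)-2-(2-hydroxypropan-2-yl)-5-methyl-4-(prop-1-en-2-yl)cyclohexan-1-one (epimers at C2) | C[C@@]1(CCC=C)CC(=O)C(C(C)(C)O)C[C@H]1C(C)=C
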